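**Plan**

- Retrosynthesis: the phenol is first masked as its benzyl ether. The ester is then cut at two bonds at once, C1–C2 and C1–O(pentacosyl), which removes C1 as carbon monoxide and leaves a 4-oxygenated styrene and pentacosan-1-ol. The styrene C=C is cut back to the aryl aldehyde.
- Enabling feature: the ester carbonyl carbon C1 is a lone carbon between the C2–C3 ethylene arm on the para-oxygenated benzene ring and the pentacosyl oxygen, so CO can supply it.
- Forward: aldehyde 1 is methylenated to styrene 4. Then 4, CO and the C25 alcohol are joined in one operation to give the full chain in 7. Debenzylation gives 8.
- Rings: the benzene ring is bought intact and no ring is formed.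
- Stereochemistry: none to set. The only selectivity issue is linear versus branched carbonylation in step 2.

Key step: step 2

Remark: the target has no stereocentre and no configured double bond, so "single enantiomer" is taken to mean the one achiral compound drawn.

**Route**

Step 1
Reactants: 1 4-(benzyloxy)benzaldehyde; 2 methyltriphenylphosphonium bromide
Product: 4 1-(benzyloxy)-4-ethenylbenzene, via methylenetriphenylphosphorane 3 (not isolated)
Conditions: KOtBu, THF, 0 °C to rt
Reagents that add atoms: none
Why: Wittig methylenation, in which the non-stabilised ylide 3 formed from 2 and KOtBu adds to the non-enolisable aldehyde 1 and the oxaphosphetane collapses to the terminal alkene, the benzyl ether being inert to the base.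

Step 2
Reactants: 4 1-(benzyloxy)-4-ethenylbenzene; 5 carbon monoxide; 6 pentacosan-1-ol
Product: 7 pentacosyl 3-[4-(benzyloxy)phenyl]propanoate
Conditions: Pd(OAc)2 (1 mol%), 1,2-bis(di-tert-butylphosphinomethyl)benzene (4 mol%), MeSO3H (5 mol%), CO (30 bar), toluene, 90 °C, 4 (1.2 equiv) added slowly
Reagents that add atoms: none
Why: Hydroalkoxycarbonylation through the palladium-hydride cycle: the cationic diphosphine–Pd–H formed from Pd(OAc)2, the ligand and MeSO3H adds across the vinyl group of 4, CO inserts into the linear 2-arylethyl–Pd bond to give the acyl complex (new C1–C2 bond), and alcoholysis of that acyl by 6 forms the C1–O ester bond and regenerates Pd–H. The closest known reaction type is the linear-selective hydromethoxycarbonylation of styrenes with palladium and bulky chelating bis(di-tert-butylphosphino) ligands, here run with a stoichiometric primary alcohol in toluene in place of methanol as solvent. No ring closes and no stereocentre is created. The selectivity needed is regiochemical, the linear 3-arylpropanoate over the branched 2-arylpropanoate: hydride insertion is reversible, and the tert-butyl groups of the ligand make CO insertion and alcoholysis at the crowded benzylic palladium slow, so the branched alkyl should drain back through the alkene into the linear acyl. The benzyl ether removes the free phenol as a competing O-nucleophile and avoids the ready polymerisation of the free vinylphenol; because a para-alkoxystyrene remains open to acid-initiated oligomerisation, the acid is held at a few mol% buffered by excess phosphine and 4 is fed slowly into the CO-saturated mixture.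

Step 3
Reactants: 7 pentacosyl 3-[4-(benzyloxy)phenyl]propanoate
Product: 8 pentacosyl 3-(4-hydroxyphenyl)propanoate
Conditions: H2 (1 atm), 10% Pd/C, EtOAc–THF, rt to 40 °C
Reagents that add atoms: none
Why: Heterogeneous catalytic hydrogenolysis of the aryl benzyl ether cleaves the benzylic C–O bond under neutral conditions that should leave the alkyl ester, the saturated chain and the phenol ring untouched.

**Compound list**

1 | 4-(benzyloxy)benzaldehyde | O=Cc1ccc(OCc2ccccc2)cc1 | starting material
2 | methyltriphenylphosphonium bromide | C[P+](c1ccccc1)(c1ccccc1)c1ccccc1.[Br-] | starting material
3 | methylenetriphenylphosphorane | C=P(c1ccccc1)(c1ccccc1)c1ccccc1 | intermediate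
4 | 1-(benzyloxy)-4-ethenylbenzene | C=Cc1ccc(OCc2ccccc2)cc1 | intermediate
5 | carbon monoxide | [C-]#[O+] | starting material
6 | pentacosan-1-ol | CCCCCCCCCCCCCCCCCCCCCCCCCO | starting material
7 | pentacosyl 3-[4-(benzyloxy)phenyl]propanoate | CCCCCCCCCCCCCCCCCCCCCCCCCOC(=O)CCc1ccc(OCc2ccccc2)cc1 | intermediate
8 | pentacosyl 3-(4-hydroxyphenyl)propanoate | CCCCCCCCCCCCCCCCCCCCCCCCCOC(=O)CCc1ccc(O)cc1 | target

**Summary**

Total step count: 3
Longest linear sequence: 3 steps (1 → 4 → 7 → 8)

Steps most likely to fail, riskiest first:

Step 2. Three processes could undermine it. CO insertion at the benzylic palladium could leak to the branched 2-arylpropanoate, which would be very hard to separate from the waxy linear ester. Acid-initiated oligomerisation of the electron-rich styrene could outpace carbonylation. Alcoholysis of the acyl–palladium could be slow because the alcohol is stoichiometric and dilute, not the solvent. The fallback sets out from pentacosan-1-ol 6 and makes the ester by acyl substitution instead of carbonylation. Compound 6 is heated with commercial 3-(4-hydroxyphenyl)propanoic acid and catalytic p-TsOH in toluene with azeotropic removal of water (Fischer esterification). The phenol should not be acylated under these conditions, so this should give target 8 directly, by-passing 7 and step 3. No new compound arises on the way (F0).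

Step 3. The hydrogenolysis could stall, either through poor solubility of the waxy ester near room temperature or through poisoning of the Pd/C surface by phosphine residues carried over from step 2. The fallback sets out from 7 and replaces reduction with acidolysis: trifluoroacetic acid with pentamethylbenzene as benzyl-cation scavenger in CH2Cl2 at rt. The aryl benzyl ether is protonated and the benzyl group is transferred to the scavenger, while the primary alkyl ester should survive. This returns to the route at 8. No new compound arises (F0).

Step 1. The electron-rich styrene could be lost by oligomerisation during concentration or on acidic silica, and a wet ylide could leave the conversion incomplete. The fallback sets out from aldehyde 1 and uses a Peterson olefination. Addition of (trimethylsilyl)methylmagnesium chloride in THF should give racemic 1-[4-(benzyloxy)phenyl]-2-(trimethylsilyl)ethan-1-ol F1. Treatment with KH in THF then induces syn-elimination of silanolate and comes back to the route at 4, with only volatile silicon by-products to remove.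

**Further compounds**

F0 | step 2 | none | none
F0 | step 3 | none | none
F1 | step 1 | 1-[4-(benzyloxy)phenyl]-2-(trimethylsilyl)ethan-1-ol (racemic) | C[Si](C)(C)CC(O)c1ccc(OCc2ccccc2)cc1
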